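**Compound numbers used throughout** (structures in the list after the steps): 1 2'-hydroxy-3'-methoxyacetophenone; 2 allyl bromide; 3 its allyl ether; 4, 5 dienone intermediates; 6 5'-allyl-2'-hydroxy-3'-methoxyacetophenone; 7 enaminone; 8 6-allyl-8-methoxychromone; 9 guaiacol pinacol boronate; 10 its mesylate; 11 boronic acid; 12 (2S)-flavanone; 13 enol ether; 14 iodane adduct; 15 orthoester; 16 trans ester; 17 aldehyde; 18 alcohol; 19 eugenol; 20 mesylate of the target; 21 target.

## Analysis of the target

The target 21 is a trans-2-aryl-3-(aryloxymethyl)-2,3-dihydrobenzofuran. Ring A (the benzo ring, with 5-allyl and 7-methoxy groups) is fused to the dihydrofuran ring O1–C2–C3–C3a–C7a; C2 carries ring C (4-hydroxy-3-methoxyphenyl) and C3 carries a CH2 group bound to the phenol oxygen of eugenol. The only stereocentres are the adjacent C2 (S) and C3 (R), with the aryl group and the CH2O arm on opposite faces of the five-membered ring. The two terminal allyl groups exclude hydrogenation, move into conjugation under strong base or metal hydride catalysis, and react with electrophilic oxidants. C2 is a benzylic ether carbon para to a free phenol, so acid or hot base can open the C2–O1 bond through a benzylic cation or quinone methide. C3–H is benzylic with an aryloxy group in the β position, so elimination to a benzofuran is possible. The difficulty is absolute control over two contiguous benzylic centres in an electron-rich, ionisable framework that offers only ether oxygens as handles. The strategy rests on one feature: C3 is bonded to C3a of ring A and to a single exocyclic carbon. That is the pattern left when C4a of a 2-arylchroman-4-one moves from the carbonyl carbon C4 to C3, so that C4 becomes the one-carbon arm and the six-membered ring shrinks to five. C2 is untouched by that shift and has the (2S) configuration of the natural flavanones, so one enantioselective C–aryl bond formation can carry all the chirality.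

## Retrosynthetic reasoning

**21 to 20.** The last operation is removal of a methanesulfonyl group from the ring C phenol oxygen. The phenol is kept as an electron-withdrawing sulfonate for the whole sequence because it must not compete as a nucleophile in the etherification, must not make C2 ionisable in acid, and must lower the migratory aptitude of ring C in the rearrangement.

**20 to 18 and 19.** The CH2–O bond to the eugenol oxygen is cut. This is the only bond that separates a commercial phenol (19) from a primary alcohol (18), and its formation by redox condensation touches neither stereocentre.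

**18 to 16.** The hydroxymethyl group is traced to a methyl ester at the same carbon (via aldehyde 17). The ester is the oxidation level the rearrangement delivers, and a neutral hydride reduction does not disturb the centre alpha to the carbonyl.

**16 to 12 (key disconnection).** The C3–C3a bond is cut and the ring A carbon is reattached to the ester carbon, which turns the dihydrobenzofuran ester into the chroman-4-one 12. The cut is made here because it converts a problem of two stereocentres into a problem of one. In 12 only C2 is stereogenic, and the forward shift of ring A to the alpha carbon is stereospecific, so C3 is set by relay from C2. The forward reaction must make the alpha carbon electrophilic (enol ether 13, iodane 14), move ring A rather than ring C, and leave the C2–O1 bond and the allyl group alone.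

**12 to 8 and 11.** The C2–aryl bond is cut, which leads to chromone 8 and arylboronic acid 11. A catalytic asymmetric conjugate addition makes this bond and the (2S) centre together, and it brings in ring C already carrying its sulfonate.

**8 to 6.** The pyranone ring is opened at O1–C2 and C2–C3. The chromone comes from the ortho-hydroxyacetophenone 6 and a one-carbon unit at the formate oxidation level, through enaminone 7.

**6 to 3 to 1 and 2.** The allyl group para to the phenol is traced to the allyl ether 3. Both ortho positions of 3 are substituted, so a thermal rearrangement must pass through dienones 4 and 5 and end at the para position. Ether 3 comes from 1 and 2 by O-alkylation.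

**11 to 10 to 9.** The boronic acid is traced to the pinacol ester 10 and this to the commercial phenol boronate 9, so that the aryl–boron bond is bought and only the sulfonate and the free acid have to be made.

## Alternatives that were turned down

**Alternative 1:** Both flanking aryl–carbon bonds are cut, C2–C1' (ring C) and C3–C3a (ring A), and C2–C3 is kept as the two carbons of an alkene. Forward, [3-methoxy-4-(triisopropylsilyloxy)phenyl]lithium A2 adds to boron of the (E)-alkenyl pinacol boronate A3. Pd(OAc)2 with a MandyPhos ligand then couples the ate complex with 5-allyl-1-bromo-3-methoxy-2-(methoxymethoxy)benzene A4. The arylpalladium species (divalent palladium) activates the alkene, the ring C aryl shifts from boron to the alpha carbon, and ring A is delivered anti to the beta carbon, giving boronate A1.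
- For: this is the most convergent option. Both C–aryl bonds and both stereocentres come from one catalytic enantioselective step on three simple fragments. On bonds formed per step it is stronger than the chosen route.
- Against, reactivity: a beta-substituted alkenylboronate shifts slowly, so direct Suzuki coupling of the ate complex competes. A4 is an electron-rich, ortho-substituted bromide, which undergoes slow oxidative addition and releases bromide that inhibits the cationic palladium intermediate.
- Against, stereochemistry: in A1 boron occupies the place of O1 in the target. After stereoretentive oxidation, the O1–C2 bond must therefore be closed with net retention, through the para-oxygenated benzylic cation under thermodynamic control. One of the two catalyst-set centres is discarded, and the cation can lose the C3 proton to give a stilbene.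
- Against, step economy: three different protecting groups and about six further steps follow the key step, against three in the chosen route.
- What the chosen route offers instead: one protecting group, a stereocentre that stays fixed while the second is relayed from it, and the risk in one rearrangement of a known type.

**Alternative 2:** O1–C2 and C2–C3 are cut, so that C2 with ring C enters as a one-carbon unit in a formal [4+1] annulation. Forward, Cs2CO3 eliminates sulfinate from 4-allyl-2-[2-(4-allyl-2-methoxyphenoxy)-1-(p-tolylsulfonyl)ethyl]-6-methoxyphenol A6 to give an ortho-quinone methide of ring A. The same base deprotonates the ring C benzylsulfonium salt, taken here as 1-[4-(tert-butyldimethylsilyloxy)-3-methoxybenzyl]tetrahydrothiophenium bromide A7. The ylide carbon adds to the methide carbon (C2–C3) and the phenoxide displaces the sulfide at C2 in a 5-exo-tet closure (O1–C2), giving the O-silyl target A5.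
- For: the eugenyl ether is already in place, so A5 is one desilylation from the target. The conditions are mild and spare the allyl groups, and the trans relation follows from the anti arrangement of the betaine. On steps after the key step (one against three) and on mildness this alternative is stronger.
- Against, absolute configuration: the step creates both stereocentres from two achiral partners. A7 as drawn gives a racemate, so a chiral sulfide or chiral catalyst must control a semi-stabilised benzylic ylide. The reversible betaine formation that secures trans also works against enantiocontrol.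
- Against, stability: the methide carbon carries a CH2OAr group, and such quinone methides tautomerise to 2-vinylphenols by hydrogen shift. The sulfonyl-bearing carbon of A6 has an aryloxy leaving group in the beta position, so E1cB loss of the eugenol phenoxide competes under the same base.
- Against, supply: A6 and A7 each need several steps.
- What the chosen route offers instead: the absolute configuration is set in a catalytic step with a well-understood facial model and is then transferred. The price is two more steps at the end.

**Alternative 3:** C3–C3a and the C–O bond of the hydroxymethyl group are cut, and C2 is installed beforehand as the stereocentre of an aryl 1-arylallyl ether. Forward, Bu3SnH under air converts the iodide tert-butyl{4-[(1S)-1-(4-allyl-2-iodo-6-methoxyphenoxy)prop-2-en-1-yl]-2-methoxyphenoxy}dimethylsilane A9 into the C3a aryl radical. This closes 5-exo-trig on the internal alkene carbon (C3–C3a). The primary radical is trapped by O2 and the hydroperoxide is reduced, giving alcohol A8, the silyl analogue of 18.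
- For: the ring, the C3 centre and the oxygen function arrive together at the right oxidation level, with no ester reduction. Aryl radical cyclisations are fast and indifferent to the electron-rich arenes. In redox economy this alternative is stronger.
- Against, stereochemistry: the C3 configuration depends only on a conformational preference of the C2 aryl group in the cyclisation transition state. This gives a trans preference but no stereospecificity, and the product cannot be equilibrated.
- Against, chemoselectivity: the primary radical partitions between O2 and the tin hydride. Oxygen and tin radicals also meet a C2–H that is benzylic, allylic and alpha to oxygen, and two allylarene CH2 groups, so autoxidation is likely.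
- Against, supply: A9 is an enantiopure ether of an electron-rich secondary benzylic and allylic alcohol with a 2,6-disubstituted phenol. It is prone to ionisation and allylic transposition during its own synthesis.
- What the chosen route offers instead: C3 is fixed by an invertive 1,2-shift whose outcome also matches the thermodynamic preference, and no radical or oxygen chemistry is run in the presence of three alkenes.

Key step: step 7

Remark (assumption on the chemistry): the sense of induction in step 6 is taken from the model for six-membered cyclic enones, in which (S)-configured biaryl bisphosphines on rhodium give the (S)-beta-aryl ketone. The substituents at the beta carbon of the chromone map onto that case without a change of descriptor, so the (S)-ligand is specified for 12.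

## Route

**Step 1**
Reactants: 1 1-(2-hydroxy-3-methoxyphenyl)ethanone; 2 allyl bromide
Product: 3 1-(2-allyloxy-3-methoxyphenyl)ethanone
Conditions: K2CO3, DMF, 60 °C
Reagents that add atoms: none
Why: Williamson ether synthesis; the phenoxide, although hydrogen-bonded to the acetyl group, should be O-alkylated cleanly by the allylic bromide in a dipolar aprotic solvent.

**Step 2**
Reactants: 3 1-(2-allyloxy-3-methoxyphenyl)ethanone
Product: 6 1-(5-allyl-2-hydroxy-3-methoxyphenyl)ethanone, via ortho-dienone 4 (not isolated), via para-dienone 5 (not isolated)
Conditions: PhNEt2, 200 °C, sealed vessel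
Reagents that add atoms: none
Why: Para-Claisen rearrangement: with both ortho positions substituted the first [3,3] shift gives dienone 4, which cannot enolise, so a Cope shift carries the allyl group to the free para position (5) and tautomerisation restores the phenol; two successive allyl inversions return the terminal alkene unchanged.

**Step 3**
Reactants: 6 1-(5-allyl-2-hydroxy-3-methoxyphenyl)ethanone
Product: 8 6-allyl-8-methoxy-4H-chromen-4-one, via enaminone 7 (not isolated)
Conditions: Me2NCH(OMe)2, 100 °C; evaporate; conc. HCl, CH2Cl2, 40 °C
Reagents that add atoms: N,N-dimethylformamide dimethyl acetal, COC(OC)N(C)C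
Why: Enaminone route to chromones: condensation of the methyl ketone gives the vinylogous amide 7, and acid promotes conjugate addition of the phenol and loss of dimethylamine (addition–elimination); the isolated alkene should not react with HCl under these conditions.

**Step 4**
Reactants: 9 2-methoxy-4-(4,4,5,5-tetramethyl-1,3,2-dioxaborolan-2-yl)phenol
Product: 10 2-methoxy-4-(4,4,5,5-tetramethyl-1,3,2-dioxaborolan-2-yl)phenyl methanesulfonate
Conditions: MsCl, Et3N, CH2Cl2, 0 °C
Reagents that add atoms: methanesulfonyl chloride, CS(=O)(=O)Cl
Why: O-sulfonylation of the phenol; the pinacol boronate is inert to MsCl and amine, and the mesylate is an electron-withdrawing phenol protection that should survive acid, oxidant, hydride and Mitsunobu conditions.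

**Step 5**
Reactants: 10 2-methoxy-4-(4,4,5,5-tetramethyl-1,3,2-dioxaborolan-2-yl)phenyl methanesulfonate
Product: 11 [3-methoxy-4-(methylsulfonyloxy)phenyl]boronic acid
Conditions: NaIO4, NH4OAc, acetone/H2O, rt
Reagents that add atoms: water, O
Why: Periodate glycol cleavage removes the pinacol released in the hydrolysis equilibrium and so drives the ester to the free boronic acid, which transmetalates to rhodium at room temperature; this fragment contains no alkene.

**Step 6**
Reactants: 8 6-allyl-8-methoxy-4H-chromen-4-one; 11 [3-methoxy-4-(methylsulfonyloxy)phenyl]boronic acid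
Product: 12 (2S)-6-allyl-8-methoxy-2-[3-methoxy-4-(methylsulfonyloxy)phenyl]chroman-4-one
Conditions: [RhCl(C2H4)2]2 (2.5 mol%), (S)-MeO-F12-BIPHEP [(S)-6,6'-dimethoxybiphenyl-2,2'-diylbis(bis(3,4,5-trifluorophenyl)phosphine)] (5.5 mol%), aq. KOH (0.2 equiv), toluene/H2O, 25 °C
Reagents that add atoms: none
Why: Hayashi–Miyaura asymmetric 1,4-addition: aryl transfer from boron to the hydroxorhodium complex, insertion of the chromone C2=C3 bond and hydrolysis of the rhodium enolate, with the bisphosphine selecting the face of C2 that gives the (2S) centre; the electron-poor ligand should let the electron-rich chromone react at room temperature, where base-induced opening of the flavanone to the chalcone is slow, and arylrhodium (monovalent rhodium) does not add to the isolated allyl group.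

**Step 7**
Reactants: 12 (2S)-6-allyl-8-methoxy-2-[3-methoxy-4-(methylsulfonyloxy)phenyl]chroman-4-one
Product: 16 methyl (2S,3S)-5-allyl-7-methoxy-2-[3-methoxy-4-(methylsulfonyloxy)phenyl]-2,3-dihydrobenzofuran-3-carboxylate, via enol ether 13 (not isolated), via iodane adduct 14 (not isolated), via orthoester 15 (not isolated)
Conditions: PhI(OAc)2 (1.1 equiv), conc. H2SO4 (0.5 equiv), HC(OMe)3, 0 °C to rt; then H2O
Reagents that add atoms: trimethyl orthoformate, COC(OC)OC; water, O
Why: Acid and orthoformate convert the ketone into enol ether 13; the trivalent iodine electrophile attacks C3 on the face away from the C2 aryl group and methanol adds at C4, giving ketal iodane 14 with iodine trans to the aryl group. The C4–C4a bond lies anti-periplanar to this equatorial C3–I bond, so C4a of ring A migrates from C4 to C3 as iodobenzene leaves; this forms C3–C3a and closes the dihydrofuran ring by ring contraction through a phenonium-like bridged transition state, not by a cyclisation of a chain. The dimethoxycarbenium ion left at the old C4 is captured by methanol as orthoester 15 and hydrolysed to the methyl ester on aqueous work-up. The closest known reaction type is the oxidative ring contraction of flavanones with PhI(OAc)2 or Tl(NO3)3 in trimethyl orthoformate to methyl trans-2-aryl-2,3-dihydrobenzofuran-3-carboxylates, a semipinacol-type 1,2-aryl shift. The new centre C3 is controlled by C2: anti iodination followed by migration with inversion at C3 places the ester carbon trans to the aryl group, which is also the more stable arrangement, while C2 takes part in no bond change. The step needs ring A to migrate in preference to ring C, the iodane to rearrange before solvolysis or elimination, the enol ether to outcompete the terminal alkene for the oxidant, and the C2–O1 bond to resist acid. These are secured by O1 ortho to the migrating carbon, by the para mesylate, which lowers both the migratory aptitude of ring C and the stability of a cation at C2, and by the much higher nucleophilicity of the enol ether towards a small excess of oxidant.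

**Step 8**
Reactants: 16 methyl (2S,3S)-5-allyl-7-methoxy-2-[3-methoxy-4-(methylsulfonyloxy)phenyl]-2,3-dihydrobenzofuran-3-carboxylate
Product: 18 [(2S,3R)-5-allyl-7-methoxy-2-[3-methoxy-4-(methylsulfonyloxy)phenyl]-2,3-dihydrobenzofuran-3-yl]methanol, via aldehyde 17 (not isolated)
Conditions: i-Bu2AlH (3 equiv), CH2Cl2, −78 to 0 °C; aq. potassium sodium tartrate
Reagents that add atoms: none
Why: Ester reduction through aldehyde 17 with a neutral aluminium hydride at low temperature; the aryl sulfonate, terminal alkenes and benzylic ether should be untouched and the centre alpha to the carbonyl is not epimerised (the descriptor at C3 changes from S to R only because the CH2OH group ranks below C2).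

**Step 9**
Reactants: 18 [(2S,3R)-5-allyl-7-methoxy-2-[3-methoxy-4-(methylsulfonyloxy)phenyl]-2,3-dihydrobenzofuran-3-yl]methanol; 19 eugenol (4-allyl-2-methoxyphenol)
Product: 20 4-[(2S,3R)-5-allyl-3-[(4-allyl-2-methoxyphenoxy)methyl]-7-methoxy-2,3-dihydrobenzofuran-2-yl]-2-methoxyphenyl methanesulfonate
Conditions: PPh3, DIAD, THF, 0 °C to rt
Reagents that add atoms: none
Why: Mitsunobu reaction: the primary alcohol is activated on phosphorus and displaced by the phenoxide of 19 in an SN2 reaction at the CH2 group, so neither stereocentre is involved; the ring C phenol is masked and cannot compete.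

**Step 10**
Reactants: 20 4-[(2S,3R)-5-allyl-3-[(4-allyl-2-methoxyphenoxy)methyl]-7-methoxy-2,3-dihydrobenzofuran-2-yl]-2-methoxyphenyl methanesulfonate
Product: 21 4-[(2S,3R)-5-allyl-3-[(4-allyl-2-methoxyphenoxy)methyl]-7-methoxy-2,3-dihydrobenzofuran-2-yl]-2-methoxyphenol (CNP0138854.1)
Conditions: KOH, MeOH/THF/H2O, 50 °C; then aq. NH4Cl
Reagents that add atoms: none
Why: Basic hydrolysis of the aryl methanesulfonate releases the phenoxide, protonated on work-up; aqueous-methanolic KOH at 50 °C should be too mild to move the allyl double bonds into conjugation or to open the dihydrofuran ring, and neither stereocentre carries an acidic hydrogen.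

## Compound list

1 | 1-(2-hydroxy-3-methoxyphenyl)ethanone (2'-hydroxy-3'-methoxyacetophenone) | CC(=O)c1cccc(OC)c1O | starting material
2 | allyl bromide | C=CCBr | starting material
3 | 1-(2-allyloxy-3-methoxyphenyl)ethanone | CC(=O)c1cccc(OC)c1OCC=C | intermediate
4 | 2-acetyl-6-allyl-6-methoxycyclohexa-2,4-dien-1-one (racemic ortho-dienone) | CC(=O)C1=CC=CC(CC=C)(OC)C1=O | intermediate (not isolated)
5 | 2-acetyl-4-allyl-6-methoxycyclohexa-2,5-dien-1-one (racemic para-dienone) | CC(=O)C1=CC(CC=C)C=C(OC)C1=O | intermediate (not isolated)
6 | 1-(5-allyl-2-hydroxy-3-methoxyphenyl)ethanone | CC(=O)c1cc(CC=C)cc(OC)c1O | intermediate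
7 | (E)-1-(5-allyl-2-hydroxy-3-methoxyphenyl)-3-(dimethylamino)prop-2-en-1-one | CN(C)/C=C/C(=O)c1cc(CC=C)cc(OC)c1O | intermediate (not isolated)
8 | 6-allyl-8-methoxy-4H-chromen-4-one | C=CCc1cc(OC)c2occc(=O)c2c1 | intermediate
9 | 2-methoxy-4-(4,4,5,5-tetramethyl-1,3,2-dioxaborolan-2-yl)phenol | COc1cc(B2OC(C)(C)C(C)(C)O2)ccc1O | starting material
10 | 2-methoxy-4-(4,4,5,5-tetramethyl-1,3,2-dioxaborolan-2-yl)phenyl methanesulfonate | COc1cc(B2OC(C)(C)C(C)(C)O2)ccc1OS(C)(=O)=O | intermediate
11 | [3-methoxy-4-(methylsulfonyloxy)phenyl]boronic acid | COc1cc(B(O)O)ccc1OS(C)(=O)=O | intermediate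
12 | (2S)-6-allyl-8-methoxy-2-[3-methoxy-4-(methylsulfonyloxy)phenyl]chroman-4-one | C=CCc1cc(OC)c2O[C@@H](CC(=O)c2c1)c1ccc(OS(C)(=O)=O)c(OC)c1 | intermediate
13 | (2S)-6-allyl-4,8-dimethoxy-2-[3-methoxy-4-(methylsulfonyloxy)phenyl]-2H-chromene | C=CCc1cc(OC)c2O[C@@H](C=C(OC)c2c1)c1ccc(OS(C)(=O)=O)c(OC)c1 | intermediate (not isolated)
14 | (2R,3R)-3-[acetoxy(phenyl)-λ3-iodanyl]-6-allyl-4,4,8-trimethoxy-2-[3-methoxy-4-(methylsulfonyloxy)phenyl]chromane (iodine trans to the aryl group; C2 spatially unchanged, descriptor R because C3 now outranks the aryl group) | C=CCc1cc(OC)c2O[C@@H]([C@@H](I(OC(C)=O)c3ccccc3)C(OC)(OC)c2c1)c1ccc(OS(C)(=O)=O)c(OC)c1 | intermediate (not isolated)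
15 | (2S,3S)-5-allyl-7-methoxy-2-[3-methoxy-4-(methylsulfonyloxy)phenyl]-3-(trimethoxymethyl)-2,3-dihydrobenzofuran | COC(OC)(OC)[C@H]1c2cc(CC=C)cc(OC)c2O[C@@H]1c1ccc(OS(C)(=O)=O)c(OC)c1 | intermediate (not isolated)
16 | methyl (2S,3S)-5-allyl-7-methoxy-2-[3-methoxy-4-(methylsulfonyloxy)phenyl]-2,3-dihydrobenzofuran-3-carboxylate (trans) | COC(=O)[C@H]1c2cc(CC=C)cc(OC)c2O[C@@H]1c1ccc(OS(C)(=O)=O)c(OC)c1 | intermediate
17 | (2S,3S)-5-allyl-7-methoxy-2-[3-methoxy-4-(methylsulfonyloxy)phenyl]-2,3-dihydrobenzofuran-3-carbaldehyde | O=C[C@H]1c2cc(CC=C)cc(OC)c2O[C@@H]1c1ccc(OS(C)(=O)=O)c(OC)c1 | intermediate (not isolated)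
18 | [(2S,3R)-5-allyl-7-methoxy-2-[3-methoxy-4-(methylsulfonyloxy)phenyl]-2,3-dihydrobenzofuran-3-yl]methanol | OC[C@H]1c2cc(CC=C)cc(OC)c2O[C@@H]1c1ccc(OS(C)(=O)=O)c(OC)c1 | intermediate
19 | eugenol (4-allyl-2-methoxyphenol) | C=CCc1ccc(O)c(OC)c1 | starting material
20 | 4-[(2S,3R)-5-allyl-3-[(4-allyl-2-methoxyphenoxy)methyl]-7-methoxy-2,3-dihydrobenzofuran-2-yl]-2-methoxyphenyl methanesulfonate | C=CCc1ccc(OC[C@H]2c3cc(CC=C)cc(OC)c3O[C@@H]2c2ccc(OS(C)(=O)=O)c(OC)c2)c(OC)c1 | intermediate
21 | 4-[(2S,3R)-5-allyl-3-[(4-allyl-2-methoxyphenoxy)methyl]-7-methoxy-2,3-dihydrobenzofuran-2-yl]-2-methoxyphenol | C=CCc1ccc(OC[C@H]2c3cc(CC=C)cc(OC)c3O[C@@H]2c2ccc(O)c(OC)c2)c(OC)c1 | target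

## Step count and least certain steps

Total: 10 steps. Longest linear sequence: 8 steps (1, 2, 3, 6, 7, 8, 9, 10); the ring C branch (steps 4 and 5) joins at step 6.

**Step 7 (key step).** Three processes are most likely to intervene. The iodane may undergo solvolysis or elimination at C3 before ring A shifts. The acid-activated trivalent iodine reagent may attack a terminal alkene. Acid may open the C2–O1 bond and so erode the enantiomeric purity. The fallback keeps the same shift of ring A from C4 to C3 but runs it without acid or oxidant, as a Wolff ring contraction, setting out from 12 and returning at 16. Ketone 12 would be deprotonated with LiN(SiMe3)2 at −78 °C and acylated with 2,2,2-trifluoroethyl trifluoroacetate to give (2S)-6-allyl-8-methoxy-2-[3-methoxy-4-(methylsulfonyloxy)phenyl]-3-(trifluoroacetyl)chroman-4-one F1. Deacylative diazo transfer with methanesulfonyl azide and Et3N would give (2R)-6-allyl-3-diazo-8-methoxy-2-[3-methoxy-4-(methylsulfonyloxy)phenyl]chroman-4-one F2 (same spatial arrangement at C2; the descriptor changes with the priorities). Irradiation in methanol would expel nitrogen and, because only the substituent on the carbonyl carbon can migrate, send ring A to C3 to give the ketene (2R)-5-allyl-7-methoxy-2-[3-methoxy-4-(methylsulfonyloxy)phenyl]-3-(oxomethylidene)-2,3-dihydrobenzofuran F3. Methanol adds to F3 to give 16 together with its cis epimer methyl (2S,3R)-5-allyl-7-methoxy-2-[3-methoxy-4-(methylsulfonyloxy)phenyl]-2,3-dihydrobenzofuran-3-carboxylate F4, and DBU in CH2Cl2 would equilibrate F4 to the trans ester 16.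

**Step 6.** Turnover may be low with the electron-rich chromone, the facial selectivity may be lower than or opposite to the model, and base may open the product to the chalcone and racemise it. The fallback builds the flavanone without a chromone and resolves it, setting out from 6 and returning at 12. Pyrrolidine-mediated aldol condensation of 6 with 4-formyl-2-methoxyphenyl methanesulfonate F5 (from vanillin, MsCl and Et3N) would give (E)-1-(5-allyl-2-hydroxy-3-methoxyphenyl)-3-[3-methoxy-4-(methylsulfonyloxy)phenyl]prop-2-en-1-one F6. This closes by oxa-Michael addition (completed with NaOAc in hot ethanol) to racemic 6-allyl-8-methoxy-2-[3-methoxy-4-(methylsulfonyloxy)phenyl]chroman-4-one F7. Kinetic resolution by Noyori-type asymmetric transfer hydrogenation with RuCl(p-cymene)[(R,R)-TsDPEN] and HCO2H/Et3N, stopped near half conversion, is expected to reduce the (2R)-ketone to (2R,4R)-6-allyl-8-methoxy-2-[3-methoxy-4-(methylsulfonyloxy)phenyl]chroman-4-ol F8 and leave 12.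

**Step 2.** At 200 °C dienone 4 may aromatise by loss of its methoxy or acetyl substituent instead of undergoing the Cope shift, and the product may decompose thermally. The fallback replaces the sigmatropic route by cross-coupling, setting out from 1 and returning at 6. Bromination of 1 with NBS in MeCN should go para to the hydroxyl group and give 1-(5-bromo-2-hydroxy-3-methoxyphenyl)ethanone F9. Stille coupling of F9 with allyltributylstannane and Pd(PPh3)4 (zerovalent palladium) in DMF at 90 °C would give 6.

**Step 9.** The activated alcohol may lose the benzylic C3 proton (elimination to the exocyclic alkene and on to the 3-methylbenzofuran), and substitution at the beta-branched carbon may be slow. The fallback separates activation from substitution, setting out from 18 and returning at 20. MsCl and Et3N would give [(2S,3R)-5-allyl-7-methoxy-2-[3-methoxy-4-(methylsulfonyloxy)phenyl]-2,3-dihydrobenzofuran-3-yl]methyl methanesulfonate F10. F10 would then be displaced by the phenoxide of 19 (Cs2CO3, DMF, 50 °C) in a Williamson ether synthesis to give 20.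

## Further compounds

F1 | step 7 | (2S)-6-allyl-8-methoxy-2-[3-methoxy-4-(methylsulfonyloxy)phenyl]-3-(trifluoroacetyl)chroman-4-one (C3 undefined, largely enolised) | C=CCc1cc(OC)c2O[C@@H](C(C(=O)C(F)(F)F)C(=O)c2c1)c1ccc(OS(C)(=O)=O)c(OC)c1
F2 | step 7 | (2R)-6-allyl-3-diazo-8-methoxy-2-[3-methoxy-4-(methylsulfonyloxy)phenyl]chroman-4-one | C=CCc1cc(OC)c2O[C@@H](C(=[N+]=[N-])C(=O)c2c1)c1ccc(OS(C)(=O)=O)c(OC)c1
F3 | step 7 | (2R)-5-allyl-7-methoxy-2-[3-methoxy-4-(methylsulfonyloxy)phenyl]-3-(oxomethylidene)-2,3-dihydrobenzofuran | O=C=C1c2cc(CC=C)cc(OC)c2O[C@@H]1c1ccc(OS(C)(=O)=O)c(OC)c1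
F4 | step 7 | methyl (2S,3R)-5-allyl-7-methoxy-2-[3-methoxy-4-(methylsulfonyloxy)phenyl]-2,3-dihydrobenzofuran-3-carboxylate (cis) | COC(=O)[C@@H]1c2cc(CC=C)cc(OC)c2O[C@@H]1c1ccc(OS(C)(=O)=O)c(OC)c1
F5 | step 6 | 4-formyl-2-methoxyphenyl methanesulfonate | COc1cc(C=O)ccc1OS(C)(=O)=O
F6 | step 6 | (E)-1-(5-allyl-2-hydroxy-3-methoxyphenyl)-3-[3-methoxy-4-(methylsulfonyloxy)phenyl]prop-2-en-1-one | C=CCc1cc(OC)c(O)c(c1)C(=O)/C=C/c1ccc(OS(C)(=O)=O)c(OC)c1
F7 | step 6 | racemic 6-allyl-8-methoxy-2-[3-methoxy-4-(methylsulfonyloxy)phenyl]chroman-4-one | C=CCc1cc(OC)c2OC(CC(=O)c2c1)c1ccc(OS(C)(=O)=O)c(OC)c1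
F8 | step 6 | (2R,4R)-6-allyl-8-methoxy-2-[3-methoxy-4-(methylsulfonyloxy)phenyl]chroman-4-ol (cis) | C=CCc1cc(OC)c2O[C@H](C[C@@H](O)c2c1)c1ccc(OS(C)(=O)=O)c(OC)c1
F9 | step 2 | 1-(5-bromo-2-hydroxy-3-methoxyphenyl)ethanone | CC(=O)c1cc(Br)cc(OC)c1O
F10 | step 9 | [(2S,3R)-5-allyl-7-methoxy-2-[3-methoxy-4-(methylsulfonyloxy)phenyl]-2,3-dihydrobenzofuran-3-yl]methyl methanesulfonate | CS(=O)(=O)OC[C@H]1c2cc(CC=C)cc(OC)c2O[C@@H]1c1ccc(OS(C)(=O)=O)c(OC)c1
A1 | alternative 1 | 2-[(1S,2R)-2-[5-allyl-3-methoxy-2-(methoxymethoxy)phenyl]-3-(tert-butyldimethylsilyloxy)-1-[3-methoxy-4-(triisopropylsilyloxy)phenyl]propyl]-4,4,5,5-tetramethyl-1,3,2-dioxaborolane | CC(C)(C)[Si](C)(C)OC[C@@H](c1cc(CC=C)cc(OC)c1OCOC)[C@H](B1OC(C)(C)C(C)(C)O1)c1ccc(O[Si](C(C)C)(C(C)C)C(C)C)c(OC)c1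
A2 | alternative 1 | [3-methoxy-4-(triisopropylsilyloxy)phenyl]lithium | [Li]c1ccc(O[Si](C(C)C)(C(C)C)C(C)C)c(OC)c1
A3 | alternative 1 | (E)-tert-butyldimethyl{[3-(4,4,5,5-tetramethyl-1,3,2-dioxaborolan-2-yl)prop-2-en-1-yl]oxy}silane | CC(C)(C)[Si](C)(C)OC/C=C/B1OC(C)(C)C(C)(C)O1
A4 | alternative 1 | 5-allyl-1-bromo-3-methoxy-2-(methoxymethoxy)benzene | C=CCc1cc(Br)c(OCOC)c(OC)c1
A5 | alternative 2 | (2S,3R)-5-allyl-3-[(4-allyl-2-methoxyphenoxy)methyl]-2-[4-(tert-butyldimethylsilyloxy)-3-methoxyphenyl]-7-methoxy-2,3-dihydrobenzofuran | C=CCc1ccc(OC[C@H]2c3cc(CC=C)cc(OC)c3O[C@@H]2c2ccc(O[Si](C)(C)C(C)(C)C)c(OC)c2)c(OC)c1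
A6 | alternative 2 | 4-allyl-2-[2-(4-allyl-2-methoxyphenoxy)-1-(p-tolylsulfonyl)ethyl]-6-methoxyphenol (racemic) | C=CCc1cc(OC)c(O)c(c1)C(COc1ccc(CC=C)cc1OC)S(=O)(=O)c1ccc(C)cc1
A7 | alternative 2 | 1-[4-(tert-butyldimethylsilyloxy)-3-methoxybenzyl]tetrahydrothiophenium bromide | COc1cc(C[S+]2CCCC2)ccc1O[Si](C)(C)C(C)(C)C.[Br-]
A8 | alternative 3 | [(2S,3R)-5-allyl-2-[4-(tert-butyldimethylsilyloxy)-3-methoxyphenyl]-7-methoxy-2,3-dihydrobenzofuran-3-yl]methanol | OC[C@H]1c2cc(CC=C)cc(OC)c2O[C@@H]1c1ccc(O[Si](C)(C)C(C)(C)C)c(OC)c1
A9 | alternative 3 | tert-butyl{4-[(1S)-1-(4-allyl-2-iodo-6-methoxyphenoxy)prop-2-en-1-yl]-2-methoxyphenoxy}dimethylsilane | C=C[C@H](Oc1c(I)cc(CC=C)cc1OC)c1ccc(O[Si](C)(C)C(C)(C)C)c(OC)c1
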